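**Retrosynthetic overview**
1. Target 22 ⇒ acetylfilicinic acid 14 + aryl Mannich base 20. The CH2 bridge is made last by capture of an ortho-quinone methide; the benzene ring is bought (2,4,6-trihydroxytoluene) and only decorated.
2. 14 ⇒ fully masked cyclohexa-2,4-dienone 13 ⇒ cyclobutenone 9 + siloxyalkyne 5. One thermal cascade (4π opening, [2+2], 4π opening, 6π closure) forms the C(=O)–C(CH3)2 ring bond and delivers all six ring carbons, the three oxygens, the gem-dimethyl carbon and the masked acetyl group.
3. 9 ⇒ dimethylketene + ethoxyacetylene ([2+2]); 5 ⇒ but-3-yn-2-one (acetalization, acetylide oxidation, O-silylation).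
4. Enabling feature: the quaternary C(CH3)2 ring atom between two C–O carbons makes the filicinic ring a non-aromatisable 6,6-dimethylcyclohexa-2,4-dienone with a 1,3,5-oxygen pattern. That is the electrocyclization product of a ketene whose dienyl terminus is an isopropylidene group.
5. Ring order: temporary four-membered ring of 9, temporary four-membered ring of 11, then the six-membered filicinic ring (all opened or closed in step 4); the benzene ring is present from the start.

Key step: step 4

Remark on the chemistry: the β-triketone ring of 14 and 22 is a set of rapidly interconverting enol tautomers; both are written in the tautomer of the target SMILES. The target has no stereocentre.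

Step 1
Reactants: 1 but-3-yn-2-one
Product: 2 2-ethynyl-2-methyl-1,3-dioxolane
Conditions: (Me3SiOCH2)2, Me3SiOTf (cat.), CH2Cl2, −78 → −20 °C
Reagents that add atoms: 1,2-bis(trimethylsilyloxy)ethane, C[Si](C)(C)OCCO[Si](C)(C)C
Why: Noyori acetalization converts the ynone into its dioxolane at low temperature without conjugate addition to the alkyne, driven by formation of the Si–O–Si bond.

Step 2
Reactants: 2 2-ethynyl-2-methyl-1,3-dioxolane
Product: 5 2-methyl-2-{[(triisopropylsilyl)oxy]ethynyl}-1,3-dioxolane, via lithium acetylide 3 (not isolated), via lithium ynolate 4 (not isolated)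
Conditions: n-BuLi, THF, −78 °C; then t-BuOOLi (from t-BuOOH, LiN(SiMe3)2), −78 → 0 °C; then iPr3SiOTf, −78 → 0 °C
Reagents that add atoms: tert-butyl hydroperoxide (as its lithium salt), CC(C)(C)OO; triisopropylsilyl trifluoromethanesulfonate, CC(C)[Si](C(C)C)(C(C)C)OS(=O)(=O)C(F)(F)F
Why: Electrophilic oxygen transfer from lithium tert-butyl peroxide to the lithium acetylide gives the lithium ynolate, and O-silylation with the bulky silyl triflate gives the isolable 1-siloxyalkyne (the standard acetylide-oxidation route to siloxyalkynes).

Step 3
Reactants: 6 isobutyryl chloride; 7 ethoxyacetylene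
Product: 9 3-ethoxy-4,4-dimethylcyclobut-2-en-1-one, via dimethylketene 8 (not isolated)
Conditions: Et3N, Et2O, 0 °C → rt
Reagents that add atoms: none
Why: Dehydrochlorination gives dimethylketene, which undergoes the regioselective ketene–alkoxyalkyne [2+2] cycloaddition (the nucleophilic CH carbon of the ynol ether bonds to the ketene carbonyl carbon) to give the 3-ethoxycyclobutenone.

Step 4
Reactants: 9 3-ethoxy-4,4-dimethylcyclobut-2-en-1-one; 5 2-methyl-2-{[(triisopropylsilyl)oxy]ethynyl}-1,3-dioxolane
Product: 13 5-ethoxy-6,6-dimethyl-2-(2-methyl-1,3-dioxolan-2-yl)-3-[(triisopropylsilyl)oxy]cyclohexa-2,4-dien-1-one, via vinylketene 10 (not isolated), via 4-alkenylcyclobutenone 11 (not isolated), via dienylketene 12 (not isolated)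
Conditions: 5 (1.5 equiv), toluene, 130 °C, sealed tube
Reagents that add atoms: none
Why: Proposed new method: heating opens cyclobutenone 9 by conrotatory 4π electrocyclic ring opening to vinylketene 10, whose ketene C=C adds to the siloxyalkyne in a [2+2] cycloaddition to give 11, which opens again to dienylketene 12 and closes by thermal disrotatory 6π electrocyclization, the ketene carbon bonding to the isopropylidene carbon to form the C(=O)–C(CH3)2 bond of the six-membered ring. The closest known reaction type is the cyclobutenone–alkynyl ether benzannulation (Danheiser benzannulation), together with the thermal closure of dienylketenes to cyclohexa-2,4-dienones, which is the reverse of the photochemical ring opening of 6,6-disubstituted cyclohexa-2,4-dienones; new is the use of a 3-alkoxy-4,4-dimethylcyclobutenone, so that the cascade ends at a dienone that cannot tautomerise to a phenol. The four-membered ring of 11 closes by [2+2] cycloaddition and the six-membered ring by 6π electrocyclization, in which all six ring atoms come from the ketene–diene array. Product 13 has no stereocentre, and the single stereocentre of 11 is racemic and is erased when 11 opens. The step needs regioselectivity in the [2+2] event, secured by the polarisation of the siloxyalkyne (its carbon β to oxygen, which bears the dioxolane, bonds to the electrophilic ketene carbon, placing the masked acetyl group next to the future C=O), and it needs the alkenyl group of 11 to rotate inward, secured because ring opening is reversible and only the inward isomer can cyclise. The two identical methyl groups at C4 of 9 make the torquoselectivity of the first opening irrelevant and block aromatisation at the end.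

Step 5
Reactants: 13 5-ethoxy-6,6-dimethyl-2-(2-methyl-1,3-dioxolan-2-yl)-3-[(triisopropylsilyl)oxy]cyclohexa-2,4-dien-1-one
Product: 14 acetylfilicinic acid (2-acetyl-3,5-dihydroxy-4,4-dimethylcyclohexa-2,5-dien-1-one)
Conditions: 2 M aq. HCl, THF, 50 °C
Reagents that add atoms: water, O
Why: Aqueous acid hydrolysis cleaves in one operation the silyl enol ether, the ethyl vinylogous ester and the dioxolane (acetal hydrolysis), and the resulting enolised β-triketone is stable to dilute acid.

Step 6
Reactants: 15 2,4,6-trihydroxytoluene
Product: 16 1-(2,4,6-trihydroxy-3-methylphenyl)ethanone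
Conditions: Ac2O (1.1 equiv), BF3·OEt2 (solvent), 60 °C; aq. NaOAc work-up
Reagents that add atoms: acetic anhydride, CC(=O)OC(C)=O
Why: Friedel–Crafts acylation of the phloroglucinol nucleus occurs at one of its two equivalent free positions, and the acyl group deactivates the ring against a second acylation.

Step 7
Reactants: 16 1-(2,4,6-trihydroxy-3-methylphenyl)ethanone
Product: 17 1-[4,6-bis(benzyloxy)-2-hydroxy-3-methylphenyl]ethanone
Conditions: BnBr (2.05 equiv), K2CO3, acetone, reflux
Reagents that add atoms: benzyl bromide, BrCc1ccccc1
Why: In this Williamson etherification the hydroxyl para to the acetyl group alkylates first, and of the two chelated ortho hydroxyls the one next to the ring hydrogen is less hindered than the one flanked by the methyl group, which should remain as the hydrogen-bonded phenol.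

Step 8
Reactants: 17 1-[4,6-bis(benzyloxy)-2-hydroxy-3-methylphenyl]ethanone
Product: 18 1-[4,6-bis(benzyloxy)-2-methoxy-3-methylphenyl]ethanone
Conditions: MeI, K2CO3, DMF, 50 °C
Reagents that add atoms: iodomethane, CI
Why: Williamson methylation of the only remaining phenol under more forcing conditions places the methoxy group between the acetyl and methyl groups.

Step 9
Reactants: 18 1-[4,6-bis(benzyloxy)-2-methoxy-3-methylphenyl]ethanone
Product: 19 1-(4,6-dihydroxy-2-methoxy-3-methylphenyl)ethanone
Conditions: H2 (1 atm), 10% Pd/C, EtOAc–MeOH, rt
Reagents that add atoms: none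
Why: Hydrogenolysis cleaves both benzyl ethers and leaves the aryl methyl ether and the electron-rich aryl ketone untouched.

Step 10
Reactants: 19 1-(4,6-dihydroxy-2-methoxy-3-methylphenyl)ethanone
Product: 20 1-{3-[(dimethylamino)methyl]-2,4-dihydroxy-6-methoxy-5-methylphenyl}ethanone
Conditions: 37% aq. CH2O, 40% aq. Me2NH, EtOH, rt
Reagents that add atoms: formaldehyde, C=O; dimethylamine, CNC
Why: The phenolic Mannich reaction occurs at the only unsubstituted ring carbon, which lies ortho to two hydroxyl groups.

Step 11
Reactants: 20 1-{3-[(dimethylamino)methyl]-2,4-dihydroxy-6-methoxy-5-methylphenyl}ethanone; 14 acetylfilicinic acid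
Product: 22 2-acetyl-6-[(3-acetyl-2,6-dihydroxy-4-methoxy-5-methylphenyl)methyl]-3,5-dihydroxy-4,4-dimethylcyclohexa-2,5-dien-1-one, via ortho-quinone methide 21 (not isolated)
Conditions: 1,4-dioxane, 100 °C, N2 stream
Reagents that add atoms: none
Why: The acidic triketone protonates the benzylic amine, thermal loss of dimethylamine gives the ortho-quinone methide, and Michael addition of the only free nucleophilic carbon of 14 to its CH2 terminus re-aromatises the ring; cross-selectivity follows because only 20 can supply the electrophile.

**Compound list**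
1 | but-3-yn-2-one | CC(=O)C#C | starting material
2 | 2-ethynyl-2-methyl-1,3-dioxolane | CC1(C#C)OCCO1 | intermediate
3 | lithium (2-methyl-1,3-dioxolan-2-yl)acetylide | [Li]C#CC1(C)OCCO1 | intermediate
4 | lithium 2-(2-methyl-1,3-dioxolan-2-yl)ethynolate | [Li]OC#CC1(C)OCCO1 | intermediate
5 | 2-methyl-2-{[(triisopropylsilyl)oxy]ethynyl}-1,3-dioxolane | CC1(C#CO[Si](C(C)C)(C(C)C)C(C)C)OCCO1 | intermediate
6 | isobutyryl chloride | CC(C)C(Cl)=O | starting material
7 | ethoxyacetylene | CCOC#C | starting material
8 | dimethylketene | CC(C)=C=O | intermediate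
9 | 3-ethoxy-4,4-dimethylcyclobut-2-en-1-one | CCOC1=CC(=O)C1(C)C | intermediate
10 | 3-ethoxy-4-methylpenta-1,3-dien-1-one (vinylketene) | CCOC(C=C=O)=C(C)C | intermediate
11 | 4-(1-ethoxy-2-methylprop-1-en-1-yl)-2-(2-methyl-1,3-dioxolan-2-yl)-3-[(triisopropylsilyl)oxy]cyclobut-2-en-1-one (racemic) | O=C1C(C2(C)OCCO2)=C(O[Si](C(C)C)(C(C)C)C(C)C)C1C(OCC)=C(C)C | intermediate
12 | (3E)-5-ethoxy-6-methyl-2-(2-methyl-1,3-dioxolan-2-yl)-3-[(triisopropylsilyl)oxy]hepta-1,3,5-trien-1-one (dienylketene; ketenyl carbon and dienyl terminus cis) | O=C=C(C1(C)OCCO1)/C(O[Si](C(C)C)(C(C)C)C(C)C)=C\C(OCC)=C(C)C | intermediate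
13 | 5-ethoxy-6,6-dimethyl-2-(2-methyl-1,3-dioxolan-2-yl)-3-[(triisopropylsilyl)oxy]cyclohexa-2,4-dien-1-one | CCOC1=CC(O[Si](C(C)C)(C(C)C)C(C)C)=C(C2(C)OCCO2)C(=O)C1(C)C | intermediate
14 | acetylfilicinic acid (2-acetyl-3,5-dihydroxy-4,4-dimethylcyclohexa-2,5-dien-1-one) | CC(=O)C1=C(O)C(C)(C)C(O)=CC1=O | intermediate
15 | 2,4,6-trihydroxytoluene | Cc1c(O)cc(O)cc1O | starting material
16 | 1-(2,4,6-trihydroxy-3-methylphenyl)ethanone | CC(=O)c1c(O)cc(O)c(C)c1O | intermediate
17 | 1-[4,6-bis(benzyloxy)-2-hydroxy-3-methylphenyl]ethanone | CC(=O)c1c(OCc2ccccc2)cc(OCc2ccccc2)c(C)c1O | intermediate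
18 | 1-[4,6-bis(benzyloxy)-2-methoxy-3-methylphenyl]ethanone | CC(=O)c1c(OCc2ccccc2)cc(OCc2ccccc2)c(C)c1OC | intermediate
19 | 1-(4,6-dihydroxy-2-methoxy-3-methylphenyl)ethanone | CC(=O)c1c(O)cc(O)c(C)c1OC | intermediate
20 | 1-{3-[(dimethylamino)methyl]-2,4-dihydroxy-6-methoxy-5-methylphenyl}ethanone | CC(=O)c1c(O)c(CN(C)C)c(O)c(C)c1OC | intermediate
21 | 4-acetyl-5-hydroxy-3-methoxy-2-methyl-6-methylidenecyclohexa-2,4-dien-1-one (ortho-quinone methide) | C=C1C(=O)C(C)=C(OC)C(C(C)=O)=C1O | intermediate
22 | 2-acetyl-6-[(3-acetyl-2,6-dihydroxy-4-methoxy-5-methylphenyl)methyl]-3,5-dihydroxy-4,4-dimethylcyclohexa-2,5-dien-1-one | COc1c(C)c(O)c(CC2=C(O)C(C)(C)C(O)=C(C(C)=O)C2=O)c(O)c1C(C)=O | target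

**Step count**
Total: 11 steps. Longest linear sequence: 6 steps (steps 6, 7, 8, 9, 10, 11); the filicinic branch is 5 steps (1, 2, 4, 5, 11), with step 3 feeding into step 4.

**Steps most likely to fail**

Step 4. The vinylogous-ester cyclobutenone may open too slowly, and the vinylketene may be consumed by a 1,5-hydrogen shift from its cis methyl group or by dimerisation before the hindered siloxyalkyne intercepts it. The fallback uses known chemistry and sets out from 16: dearomatising C-methylation (MeI, NaOMe, MeOH, rt) at the ring carbon that already bears the methyl group, the classical preparation of acylfilicinic acids, gives 14 after separation from the aromatic 3,5-dimethyl isomer. It comes back to the route at 14 and makes no compound outside the list.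

Step 2. The ynolate may lose alkoxide from the acetal carbon next to its carbanionic centre, or the propargylic acetal of the siloxyalkyne may ionise during silylation and purification. The fallback sets out from 9 and a second portion of 7 and introduces the acetyl group last. Heating 9 with excess 7 (toluene, sealed tube, about 100 °C, below the temperature at which 7 fragments to ketene and ethylene) should give 3,5-diethoxy-6,6-dimethylcyclohexa-2,4-dien-1-one F1 by the same cascade as step 4. Hydrolysis (2 M aq. HCl, THF, 50 °C) gives filicinic acid F2. C-acetylation at its only free nucleophilic carbon (Ac2O, BF3·OEt2) comes back to the route at 14.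

Step 7. Site selectivity between the two hydroxyls ortho to the acetyl group may be poor, and some C-benzylation of the phloroglucinol ring may occur. The fallback sets out from 16: exhaustive O-benzylation (excess BnBr, K2CO3, DMF, 60 °C) gives 1-[2,4,6-tris(benzyloxy)-3-methylphenyl]ethanone F3. Chelation-controlled mono-debenzylation with BCl3 (1 equiv, CH2Cl2, −78 °C) then removes the ortho benzyl group that is flanked by acetyl and methyl, the most congested and most basic ether oxygen. This comes back to the route at 17.

**Further compounds**
F0 | step 4 | none | none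
F1 | step 2 | 3,5-diethoxy-6,6-dimethylcyclohexa-2,4-dien-1-one | CCOC1=CC(OCC)=CC(=O)C1(C)C
F2 | step 2 | filicinic acid (3,5-dihydroxy-4,4-dimethylcyclohexa-2,5-dien-1-one) | CC1(C)C(O)=CC(=O)C=C1O
F3 | step 7 | 1-[2,4,6-tris(benzyloxy)-3-methylphenyl]ethanone | CC(=O)c1c(OCc2ccccc2)cc(OCc2ccccc2)c(C)c1OCc1ccccc1
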